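What would the flask with 33 mM of substrate hold after 8.0 min, and how near saturation would its dissolved gas stand?

common to all: gas phase 1.5 mM (held)

| flask | substrate | remark | time |
|---|---|---|---|
| zeta | 16 mM | run made earlier |  |
| eta | 66 mM | run made earlier |  |
| flask | 33 mM |  | 8.0 min |

- zeta (time / min: target / %, substrate / %): 0.500: 7.8, 91.5; 1.33: 16.6, 71.1; 3.00: 22.4, 44.1; 6.00: 19.3, 14.4
- eta (time / min: target / %, substrate / %): 0.500: 3.6, 94.6; 1.33: 4.3, 79.5; 3.00: 6.4, 54.4; 6.00: 7.5, 20.2

(standard deviation of a reading: 1 percentage point)

1. target at 8.0 min, in percent of the substrate charged
2. concentration of dissolved gas in solution at 8.0 min, in percent of saturation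

- at the start none of the gas phase is in solution

I froze one number. Between first and last readings, substrate in the zeta run fell at 0.336 min⁻¹ and in the eta run at 0.281 min⁻¹. This flask's charge is twice that of zeta and half that of eta, so I took their geometric mean, 0.307 min⁻¹, as the clearance constant: the share of the remaining substrate lost per minute, a pseudo-first-order rate constant.

The first rung was the start. The geometric mean of the first readings, 93.0% left at 0.500 min, gave a delay of 0.265 min, which I read as gas entering solution. Next came the substrate's lifetime, 3.26 min, longer than that delay. The asked time is longer still, so I reckoned 9.29% of the substrate left at 8.0 min. Then I turned to target: its readings in the zeta run fell from 22.4% at 3.00 min to 19.3% at 6.00 min, while the eta readings showed no fall by 6.00 min. I expected this flask past its peak, but put no figure of my own on target or gas.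

The forecast gave 10.5% of target and 96% of saturation: “Substrate is then about 3 mM and consumption about 1 mM/min, so the solution is near 96% of saturation.”

The flask gave 10.7% and 84.3%, so the forecast's saturation stood 12 percentage points too high.

    substrate + target → side product (k = 0.430 M⁻¹ s⁻¹)
    gas phase ⇌ dissolved gas, rate k2*(csat - [dissolved gas]) (kL = 0.120 s⁻¹)
    substrate + dissolved gas → target (k = 3.50 M⁻¹ s⁻¹)
    dissolved gas + target → over-reacted product (k = 3.50 M⁻¹ s⁻¹)

Substrate in the flask at 8.0 min stood at 8.13% against my 9.29%. The same flask read at 15 min takes the same reckoning: the clearance constant gives 1.08% of the substrate left, and that flask held 0.741%. Its dissolved gas had reached 96.6% of saturation, and its target had fallen to 2.82%.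

(The data were computed for substances that don't exist; the scatter is artificial.)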